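## Retrosynthetic overview

1. The labile β-hydroxy ketone is unmasked last: the target comes from its conjugated tautomer (C7=C7a enone, sp3 C5) by deconjugative kinetic protonation at C7 plus desilylation.
2. That tautomer comes from C7 acylation of a 2-substituted 3-methoxycyclohexenone, then 5-exo opening of a side-chain epoxide by the diketone oxygen (dihydrofuran ring closed second; C2 set by inversion).
3. The epoxide comes from Shi epoxidation of a 1-aryl-3-methylbut-2-enyl side chain.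
4. Key C3a–C3 bond: a 2-bromo vinylogous ester (enolonium equivalent of the ring α-carbon) is joined to a benzylic/allylic chloride by nickel-catalysed asymmetric reductive coupling (sets C3).
5. The carbocycle is made first and regiodefined, by intramolecular ester Wittig reaction of a keto-ylide from desymmetrised 3-silyloxyglutaric anhydride (sets C6).

Assumption: the chiral catalysts of steps 1 and 7 are taken to give the sense of induction written; if either gives the mirror-image centre, its commercial pseudo-enantiomer or enantiomer is used instead.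

## Route

Step 1
Reactants: 1 4-[(tert-butyldimethylsilyl)oxy]oxane-2,6-dione (3-silyloxyglutaric anhydride)
Product: 2 (3S)-3-[(tert-butyldimethylsilyl)oxy]-5-methoxy-5-oxopentanoic acid
Conditions: MeOH (10 equiv), hydroquinidine anthraquinone-1,4-diyl diether [(DHQD)2AQN] (10 mol %), Et2O, −40 °C
Reagents that add atoms: methanol, CO
Why: Cinchona-alkaloid-catalysed enantioselective methanolysis (desymmetrisation) of the prochiral anhydride differentiates the two acyl groups and so fixes the carbinol carbon that becomes C6 of the target.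

Step 2
Reactants: 2 (3S)-3-[(tert-butyldimethylsilyl)oxy]-5-methoxy-5-oxopentanoic acid
Product: 5 (5R)-5-[(tert-butyldimethylsilyl)oxy]-3-methoxycyclohex-2-en-1-one, via acyl imidazolide 3 (not isolated), via keto-ylide 4 (not isolated)
Conditions: 1,1′-carbonyldiimidazole, THF, 23 °C; Ph3P=CH2 (from Ph3PCH3Br, NaN(SiMe3)2), THF, −78 to 0 °C; then toluene, 110 °C
Reagents that add atoms: methyltriphenylphosphonium bromide, C[P+](c1ccccc1)(c1ccccc1)c1ccccc1.[Br-]
Why: Ylide acylation gives a keto-stabilised phosphorane whose intramolecular Wittig olefination of the methyl ester closes the six-membered ring with the methoxy group fixed on the ester-derived carbon, so no symmetric 1,3-dione is ever formed and the C6 centre stays defined.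

Step 3
Reactants: 5 (5R)-5-[(tert-butyldimethylsilyl)oxy]-3-methoxycyclohex-2-en-1-one
Product: 6 (5R)-2-bromo-5-[(tert-butyldimethylsilyl)oxy]-3-methoxycyclohex-2-en-1-one
Conditions: N-bromosuccinimide, CH2Cl2, 0 °C
Reagents that add atoms: N-bromosuccinimide, O=C1CCC(=O)N1Br
Why: Electrophilic α-bromination of the push–pull alkene of a vinylogous ester is regiospecific for C2 and turns the normally nucleophilic ring α-carbon into an electrophile.

Step 4
Reactants: 7 methyl 3-bromo-4-hydroxybenzoate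
Product: 8 methyl 3-bromo-4-[(triisopropylsilyl)oxy]benzoate
Conditions: iPr3SiCl, imidazole, DMF, 23 °C
Reagents that add atoms: chlorotriisopropylsilane, CC(C)[Si](Cl)(C(C)C)C(C)C
Why: Silylation of the phenol gives a bulky aryl silyl ether that survives the Heck, nickel, epoxidation and enolate steps and is removed by fluoride at the end.

Step 5
Reactants: 8 methyl 3-bromo-4-[(triisopropylsilyl)oxy]benzoate, 9 2-methylbut-3-en-2-ol
Product: 10 methyl 3-[(1E)-3-hydroxy-3-methylbut-1-en-1-yl]-4-[(triisopropylsilyl)oxy]benzoate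
Conditions: Pd(OAc)2 (5 mol %), P(o-tol)3 (10 mol %), Et3N, MeCN, 85 °C
Reagents that add atoms: none
Why: Mizoroki–Heck arylation of the terminal alkene gives the E-styrenyl tertiary allylic alcohol, and the silyl ether blocks cyclisation to a chromene.

Step 6
Reactants: 10 methyl 3-[(1E)-3-hydroxy-3-methylbut-1-en-1-yl]-4-[(triisopropylsilyl)oxy]benzoate
Product: 11 rac-methyl 3-(1-chloro-3-methylbut-2-en-1-yl)-4-[(triisopropylsilyl)oxy]benzoate
Conditions: HCl (4 M in 1,4-dioxane), CH2Cl2, 0 °C; used crude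
Reagents that add atoms: hydrogen chloride, Cl
Why: SN1 substitution with allylic transposition places chloride on the less substituted, benzylic terminus of the allyl cation (as in the tertiary-allylic-alcohol to prenyl-chloride conversion), and any tertiary allylic isomer feeds the same allyl radical in step 7.

Step 7
Reactants: 6 (5R)-2-bromo-5-[(tert-butyldimethylsilyl)oxy]-3-methoxycyclohex-2-en-1-one, 11 rac-methyl 3-(1-chloro-3-methylbut-2-en-1-yl)-4-[(triisopropylsilyl)oxy]benzoate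
Product: 12 methyl 3-[(1R)-1-[(4R)-4-[(tert-butyldimethylsilyl)oxy]-2-methoxy-6-oxocyclohex-1-en-1-yl]-3-methylbut-2-en-1-yl]-4-[(triisopropylsilyl)oxy]benzoate
Conditions: NiCl2(MeOCH2CH2OMe) (10 mol %), (3aR,3a′R,8aS,8a′S)-2,2′-(cyclopropane-1,1-diyl)bis(3a,8a-dihydro-8H-indeno[1,2-d][1,3]oxazole) (12 mol %), Mn powder (3 equiv), NaI (0.5 equiv), N,N-dimethylacetamide, 0 °C
Reagents that add atoms: none
Why: Proposed new method: zerovalent nickel inserts into the C–Br bond of 6 (an enolonium equivalent of the ring α-carbon), chloride 11 is reduced to the 1-aryl-3,3-dimethylallyl radical, which is captured by the chiral vinylnickel species, and ligand-controlled reductive elimination at the less hindered benzylic terminus gives the non-enolisable 1R centre (C3 of the target); the closest known reactions are the nickel/bis(oxazoline)-catalysed enantioconvergent reductive coupling of vinyl bromides with secondary benzyl chlorides and the nickel-catalysed reductive allylation of vinyl halides.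

Step 8
Reactants: 12 methyl 3-[(1R)-1-[(4R)-4-[(tert-butyldimethylsilyl)oxy]-2-methoxy-6-oxocyclohex-1-en-1-yl]-3-methylbut-2-en-1-yl]-4-[(triisopropylsilyl)oxy]benzoate
Product: 13 methyl 3-[(R)-[(4R)-4-[(tert-butyldimethylsilyl)oxy]-2-methoxy-6-oxocyclohex-1-en-1-yl][(2S)-3,3-dimethyloxiran-2-yl]methyl]-4-[(triisopropylsilyl)oxy]benzoate
Conditions: 1,2:4,5-di-O-isopropylidene-β-L-erythro-2,3-hexodiulo-2,6-pyranose (ent-Shi ketone, 30 mol %), KHSO5 (as Oxone), K2CO3, Bu4NHSO4, MeCN/CH2(OMe)2/aq. Na2B4O7 buffer, 0 °C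
Reagents that add atoms: potassium peroxymonosulfate, [K+].[O-]S(=O)(=O)OO
Why: Shi asymmetric epoxidation is reagent-controlled on the electron-rich trisubstituted alkene (the push–pull alkene of the vinylogous ester is inert), and the L-configured ketone is chosen to give the (2S)-oxirane so that SN2 opening in step 9 inverts this carbon to 2R.

Step 9
Reactants: 13 methyl 3-[(R)-[(4R)-4-[(tert-butyldimethylsilyl)oxy]-2-methoxy-6-oxocyclohex-1-en-1-yl][(2S)-3,3-dimethyloxiran-2-yl]methyl]-4-[(triisopropylsilyl)oxy]benzoate, 14 3-phenylpropanoic acid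
Product: 17 methyl 3-[(2R,3R,6R)-6-[(tert-butyldimethylsilyl)oxy]-2-(2-hydroxypropan-2-yl)-4-methoxy-7-(3-phenylpropanoyl)-2,3,5,6-tetrahydro-1-benzofuran-3-yl]-4-[(triisopropylsilyl)oxy]benzoate, via acyl imidazolide 15 (not isolated), via beta-diketone 16 (not isolated)
Conditions: 14, 1,1′-carbonyldiimidazole (1.0 equiv), THF, 23 °C (second flask); 13, LiN(iPr)2 (1.1 equiv), THF, −78 °C; combine at −78 °C, then 1,8-diazabicyclo[5.4.0]undec-7-ene, −78 to 23 °C; H2O work-up
Reagents that add atoms: none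
Why: Kinetic α′-deprotonation of the vinylogous ester (Stork–Danheiser) and C-acylation by the acyl imidazolide give a β-diketonate whose C7a oxygen opens the epoxide 5-exo at C2 with inversion (C-alkylation at C7 is geometrically impossible because the tether lies anti to C7 across the C3a–C7a bond), closing the dihydrofuran with 2R trans to the 3R aryl group and leaving the acyl ketone as a stable β-alkoxy enone.

Step 10
Reactants: 17 methyl 3-[(2R,3R,6R)-6-[(tert-butyldimethylsilyl)oxy]-2-(2-hydroxypropan-2-yl)-4-methoxy-7-(3-phenylpropanoyl)-2,3,5,6-tetrahydro-1-benzofuran-3-yl]-4-[(triisopropylsilyl)oxy]benzoate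
Product: 20 methyl 4-hydroxy-3-[(2R,3R,6R,7R)-6-hydroxy-2-(2-hydroxypropan-2-yl)-4-methoxy-7-(3-phenylpropanoyl)-2,3,6,7-tetrahydro-1-benzofuran-3-yl]benzoate, via silyl trienol ether 18 (not isolated), via C6 silyl ether 19 (not isolated)
Conditions: Me3SiOTf (3 equiv), Et3N (5 equiv), CH2Cl2, −78 to 0 °C; solvent change to THF; Bu4NF/AcOH (1:1, excess), −78 to 23 °C
Reagents that add atoms: none
Why: Soft enolisation (silyl triflate/amine) with loss of H-5 gives the silyl trienol ether carrying the target's ring diene, fluoride in an acetic acid buffer then releases the extended enolate, which is protonated kinetically at the α-carbon C7 anti to the C6 silyloxy group (deconjugative kinetic protonation, sets 7R with acyl cis to O6), and the same near-neutral fluoride removes the remaining silyl ethers.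

## Compound list

1 | 4-[(tert-butyldimethylsilyl)oxy]oxane-2,6-dione | O=C1CC(O[Si](C)(C)C(C)(C)C)CC(=O)O1 | starting material
2 | (3S)-3-[(tert-butyldimethylsilyl)oxy]-5-methoxy-5-oxopentanoic acid | OC(=O)C[C@H](O[Si](C)(C)C(C)(C)C)CC(=O)OC | intermediate
3 | methyl (3S)-3-[(tert-butyldimethylsilyl)oxy]-5-(imidazol-1-yl)-5-oxopentanoate | O=C(C[C@H](O[Si](C)(C)C(C)(C)C)CC(=O)OC)n1ccnc1 | intermediate
4 | methyl (3S)-3-[(tert-butyldimethylsilyl)oxy]-5-oxo-6-(triphenyl-λ5-phosphanylidene)hexanoate | O=C(C=P(c1ccccc1)(c1ccccc1)c1ccccc1)C[C@H](O[Si](C)(C)C(C)(C)C)CC(=O)OC | intermediate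
5 | (5R)-5-[(tert-butyldimethylsilyl)oxy]-3-methoxycyclohex-2-en-1-one | COC1=CC(=O)C[C@H](O[Si](C)(C)C(C)(C)C)C1 | intermediate
6 | (5R)-2-bromo-5-[(tert-butyldimethylsilyl)oxy]-3-methoxycyclohex-2-en-1-one | COC1=C(Br)C(=O)C[C@H](O[Si](C)(C)C(C)(C)C)C1 | intermediate
7 | methyl 3-bromo-4-hydroxybenzoate | COC(=O)c1ccc(O)c(Br)c1 | starting material
8 | methyl 3-bromo-4-[(triisopropylsilyl)oxy]benzoate | COC(=O)c1ccc(O[Si](C(C)C)(C(C)C)C(C)C)c(Br)c1 | intermediate
9 | 2-methylbut-3-en-2-ol | CC(C)(O)C=C | starting material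
10 | methyl 3-[(1E)-3-hydroxy-3-methylbut-1-en-1-yl]-4-[(triisopropylsilyl)oxy]benzoate | COC(=O)c1ccc(O[Si](C(C)C)(C(C)C)C(C)C)c(/C=C/C(C)(C)O)c1 | intermediate
11 | rac-methyl 3-(1-chloro-3-methylbut-2-en-1-yl)-4-[(triisopropylsilyl)oxy]benzoate | COC(=O)c1ccc(O[Si](C(C)C)(C(C)C)C(C)C)c(C(Cl)C=C(C)C)c1 | intermediate
12 | methyl 3-[(1R)-1-[(4R)-4-[(tert-butyldimethylsilyl)oxy]-2-methoxy-6-oxocyclohex-1-en-1-yl]-3-methylbut-2-en-1-yl]-4-[(triisopropylsilyl)oxy]benzoate | COC(=O)c1ccc(O[Si](C(C)C)(C(C)C)C(C)C)c(c1)[C@@H](C=C(C)C)C2=C(OC)C[C@@H](O[Si](C)(C)C(C)(C)C)CC2=O | intermediate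
13 | methyl 3-[(R)-[(4R)-4-[(tert-butyldimethylsilyl)oxy]-2-methoxy-6-oxocyclohex-1-en-1-yl][(2S)-3,3-dimethyloxiran-2-yl]methyl]-4-[(triisopropylsilyl)oxy]benzoate | COC(=O)c1ccc(O[Si](C(C)C)(C(C)C)C(C)C)c(c1)[C@@H]([C@@H]3OC3(C)C)C2=C(OC)C[C@@H](O[Si](C)(C)C(C)(C)C)CC2=O | intermediate
14 | 3-phenylpropanoic acid | OC(=O)CCc1ccccc1 | starting material
15 | 1-(3-phenylpropanoyl)imidazole | O=C(CCc1ccccc1)n1ccnc1 | intermediate
16 | methyl 3-[(R)-[(4R)-4-[(tert-butyldimethylsilyl)oxy]-2-methoxy-6-oxo-5-(3-phenylpropanoyl)cyclohex-1-en-1-yl][(2S)-3,3-dimethyloxiran-2-yl]methyl]-4-[(triisopropylsilyl)oxy]benzoate (C5 epimers/enol) | COC(=O)c1ccc(O[Si](C(C)C)(C(C)C)C(C)C)c(c1)[C@@H]([C@@H]3OC3(C)C)C2=C(OC)C[C@@H](O[Si](C)(C)C(C)(C)C)C(C(=O)CCc4ccccc4)C2=O | intermediate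
17 | methyl 3-[(2R,3R,6R)-6-[(tert-butyldimethylsilyl)oxy]-2-(2-hydroxypropan-2-yl)-4-methoxy-7-(3-phenylpropanoyl)-2,3,5,6-tetrahydro-1-benzofuran-3-yl]-4-[(triisopropylsilyl)oxy]benzoate | COC(=O)c1ccc(O[Si](C(C)C)(C(C)C)C(C)C)c(c1)[C@@H]2C3=C(OC)C[C@@H](O[Si](C)(C)C(C)(C)C)C(C(=O)CCc4ccccc4)=C3O[C@H]2C(C)(C)O | intermediate
18 | methyl 3-[(2R,3R,6R)-6-[(tert-butyldimethylsilyl)oxy]-4-methoxy-7-[3-phenyl-1-(trimethylsilyloxy)propylidene]-2-[2-(trimethylsilyloxy)propan-2-yl]-2,3,6,7-tetrahydro-1-benzofuran-3-yl]-4-[(triisopropylsilyl)oxy]benzoate | COC(=O)c1ccc(O[Si](C(C)C)(C(C)C)C(C)C)c(c1)[C@@H]2C3=C(O[C@H]2C(C)(C)O[Si](C)(C)C)C(=C(O[Si](C)(C)C)CCc4ccccc4)[C@H](O[Si](C)(C)C(C)(C)C)C=C3OC | intermediate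
19 | methyl 3-[(2R,3R,6R,7R)-6-[(tert-butyldimethylsilyl)oxy]-2-(2-hydroxypropan-2-yl)-4-methoxy-7-(3-phenylpropanoyl)-2,3,6,7-tetrahydro-1-benzofuran-3-yl]-4-hydroxybenzoate | COC(=O)c1ccc(O)c(c1)[C@@H]2C3=C(O[C@H]2C(C)(C)O)[C@H](C(=O)CCc4ccccc4)[C@H](O[Si](C)(C)C(C)(C)C)C=C3OC | intermediate
20 | methyl 4-hydroxy-3-[(2R,3R,6R,7R)-6-hydroxy-2-(2-hydroxypropan-2-yl)-4-methoxy-7-(3-phenylpropanoyl)-2,3,6,7-tetrahydro-1-benzofuran-3-yl]benzoate | COC(=O)c1ccc(O)c([C@@H]2C3=C(O[C@H]2C(C)(C)O)[C@H](C(=O)CCc2ccccc2)[C@H](O)C=C3OC)c1 | target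

## Step count and risk

Total steps: 10. Longest linear sequence: 7 (steps 1, 2, 3, 7, 8, 9, 10; the aryl branch 4, 5, 6, 7, 8, 9, 10 is equally long).

Three steps most likely to fail:

**Step 7 (key coupling).** Enantiocontrol with an allylic, rather than simple benzylic, radical partner is unproven, and protodebromination of 6 may compete. Fallback, setting out from 6 and 11 and coming back at 13: the same bond is made without ligand control and C3 is resolved through diastereomers. NiCl2(MeOCH2CH2OMe)/4,4′-di-tert-butyl-2,2′-bipyridine with Zn powder (the known non-selective reductive vinyl–allyl coupling) gives 12 mixed with its C3 epimer, the (1S)-butenyl epimer of 12 F1. The mixture is epoxidised as in step 8; because the oxirane centre is reagent-controlled, the products differ in the relative configuration of two adjacent carbons, so 13 is separated by chromatography from the (S)-methine epimer of 13 F2 (at most half of the material is used).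

**Step 10 (end game).** Soft enolisation of 17 may remove a side-chain α-hydrogen instead of H-5, and the transient enolate can lose the C6 silyloxy group to aromatise. Fallback, setting out from 13 and coming back at 19: the side-chain position is blocked by carrying a cinnamoyl group. (2E)-3-Phenylprop-2-enoic acid is activated as 1-[(2E)-3-phenylprop-2-enoyl]imidazole F3 and used as in step 9; the cinnamoyl β-diketone F4 cyclises to the cinnamoyl enone F5, which has no enolisable side-chain hydrogen. Me3SiOTf/Et3N can then only remove H-5 to give the silyl tetraenol ether F6. Bu4NF/AcOH at −78 °C protonates C7 and leaves the C6-silylated chalcone-type ketone F7. Chemoselective 1,4-reduction of its enone C=C with [(Ph3P)CuH]6 (cat.) under H2 in benzene/t-BuOH gives 19, which is desilylated as in the second stage of step 10.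

**Step 2 (ring closure).** A keto-stabilised ylide may not olefinate a simple methyl ester, even intramolecularly. Fallback, setting out from 4 (isolated in this variant) and coming back at 5: the acceptor is made a thioester. Saponification of 4 with LiOH gives the keto-ylide acid F8; ethanethiol with 1-ethyl-3-(3-dimethylaminopropyl)carbodiimide and 4-dimethylaminopyridine gives the keto-ylide S-ethyl thioester F9; its intramolecular Wittig reaction in toluene at 80 °C gives the vinylogous thioester F10. NaOMe in MeOH at 0 °C then exchanges ethylsulfanyl for methoxy by addition–elimination at the same carbon, so regiochemistry and the C6 centre are kept, giving 5.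

## Further compounds

F1 | step 7 | methyl 3-[(1S)-1-[(4R)-4-[(tert-butyldimethylsilyl)oxy]-2-methoxy-6-oxocyclohex-1-en-1-yl]-3-methylbut-2-en-1-yl]-4-[(triisopropylsilyl)oxy]benzoate | COC(=O)c1ccc(O[Si](C(C)C)(C(C)C)C(C)C)c(c1)[C@H](C=C(C)C)C2=C(OC)C[C@@H](O[Si](C)(C)C(C)(C)C)CC2=O
F2 | step 7 | methyl 3-[(S)-[(4R)-4-[(tert-butyldimethylsilyl)oxy]-2-methoxy-6-oxocyclohex-1-en-1-yl][(2S)-3,3-dimethyloxiran-2-yl]methyl]-4-[(triisopropylsilyl)oxy]benzoate | COC(=O)c1ccc(O[Si](C(C)C)(C(C)C)C(C)C)c(c1)[C@H]([C@@H]3OC3(C)C)C2=C(OC)C[C@@H](O[Si](C)(C)C(C)(C)C)CC2=O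
F3 | step 10 | 1-[(2E)-3-phenylprop-2-enoyl]imidazole | O=C(/C=C/c1ccccc1)n1ccnc1
F4 | step 10 | methyl 3-[(R)-[(4R)-4-[(tert-butyldimethylsilyl)oxy]-2-methoxy-6-oxo-5-[(2E)-3-phenylprop-2-enoyl]cyclohex-1-en-1-yl][(2S)-3,3-dimethyloxiran-2-yl]methyl]-4-[(triisopropylsilyl)oxy]benzoate | COC(=O)c1ccc(O[Si](C(C)C)(C(C)C)C(C)C)c(c1)[C@@H]([C@@H]3OC3(C)C)C2=C(OC)C[C@@H](O[Si](C)(C)C(C)(C)C)C(C(=O)/C=C/c4ccccc4)C2=O
F5 | step 10 | methyl 3-[(2R,3R,6R)-6-[(tert-butyldimethylsilyl)oxy]-2-(2-hydroxypropan-2-yl)-4-methoxy-7-[(2E)-3-phenylprop-2-enoyl]-2,3,5,6-tetrahydro-1-benzofuran-3-yl]-4-[(triisopropylsilyl)oxy]benzoate | COC(=O)c1ccc(O[Si](C(C)C)(C(C)C)C(C)C)c(c1)[C@@H]2C3=C(OC)C[C@@H](O[Si](C)(C)C(C)(C)C)C(C(=O)/C=C/c4ccccc4)=C3O[C@H]2C(C)(C)O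
F6 | step 10 | methyl 3-[(2R,3R,6R)-6-[(tert-butyldimethylsilyl)oxy]-4-methoxy-7-[(2E)-3-phenyl-1-(trimethylsilyloxy)prop-2-enylidene]-2-[2-(trimethylsilyloxy)propan-2-yl]-2,3,6,7-tetrahydro-1-benzofuran-3-yl]-4-[(triisopropylsilyl)oxy]benzoate | COC(=O)c1ccc(O[Si](C(C)C)(C(C)C)C(C)C)c(c1)[C@@H]2C3=C(O[C@H]2C(C)(C)O[Si](C)(C)C)C(=C(O[Si](C)(C)C)/C=C/c4ccccc4)[C@H](O[Si](C)(C)C(C)(C)C)C=C3OC
F7 | step 10 | methyl 3-[(2R,3R,6R,7R)-6-[(tert-butyldimethylsilyl)oxy]-2-(2-hydroxypropan-2-yl)-4-methoxy-7-[(2E)-3-phenylprop-2-enoyl]-2,3,6,7-tetrahydro-1-benzofuran-3-yl]-4-hydroxybenzoate | COC(=O)c1ccc(O)c(c1)[C@@H]2C3=C(O[C@H]2C(C)(C)O)[C@H](C(=O)/C=C/c4ccccc4)[C@H](O[Si](C)(C)C(C)(C)C)C=C3OC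
F8 | step 2 | (3S)-3-[(tert-butyldimethylsilyl)oxy]-5-oxo-6-(triphenyl-λ5-phosphanylidene)hexanoic acid | O=C(C=P(c1ccccc1)(c1ccccc1)c1ccccc1)C[C@H](O[Si](C)(C)C(C)(C)C)CC(=O)O
F9 | step 2 | S-ethyl (3S)-3-[(tert-butyldimethylsilyl)oxy]-5-oxo-6-(triphenyl-λ5-phosphanylidene)hexanethioate | O=C(C=P(c1ccccc1)(c1ccccc1)c1ccccc1)C[C@H](O[Si](C)(C)C(C)(C)C)CC(=O)SCC
F10 | step 2 | (5S)-5-[(tert-butyldimethylsilyl)oxy]-3-(ethylsulfanyl)cyclohex-2-en-1-one | CCSC1=CC(=O)C[C@H](O[Si](C)(C)C(C)(C)C)C1
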